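Atom labels, also used as locants in the dioxine names: lactone C1 (C=O) and C2 (CH2); dioxane ring O1–O2–C3(H)–C4(Me)–C5(H2)–C6(Me); chain C1' to C10', then phenyl.
Retrosynthesis: the lactone O–C4 bond is cut first (iodolactonisation of a C4=C5 dioxine acid), then C1–C2 and C1'–C2' (two Wittig reactions). This leaves a 1,2-dioxine with formyl groups on C3 and C6. Joining C2 to C1' turns it into a 2,3-dioxabicyclo[2.2.2]octene-7,8-diol, and cutting C3–O2 and C6–O1 together gives a cyclohexadiene cis-diol and O2.
Enabling feature: C3, C4, C5, C6, the methyl groups on C4 and C6, C2 and C1' are the eight carbons of m-xylene in the right connectivity. C2 and C1' lie on the same face of the dioxane ring, which is exactly what a temporary C2–C1' ring bond demands.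
Forward order: arene carbocycle, enzymatic dearomatisation, 1,2-dioxine ring by [4+2] addition of singlet oxygen, carbocycle opened by glycol cleavage, C1 and the phenylnonyl unit added by Wittig reactions, γ-lactone ring closed last, then chain alkene saturated and iodine removed.
Stereochemistry: toluene dioxygenase fixes two carbinol centres, and their acetonide sends O2 to the opposite face, which fixes C3 and C6. The carbinol centres are then destroyed. C4 follows from C3 because the two-atom tether can only give the cis-fused lactone, and the C5 iodide centre is erased.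

Key step: step 3

Assumption: toluene dioxygenase is taken to oxidise m-xylene at the ring bond ortho,meta to one methyl group with the same absolute sense as toluene, in preference to benzylic hydroxylation; 9-phenylnonan-1-ol is taken as a catalogue compound.

Step 1
Reactants: 1 m-xylene
Product: 2 (1S,2R)-3,5-dimethylcyclohexa-3,5-diene-1,2-diol
Conditions: E. coli JM109(pDTG601) whole cells expressing toluene dioxygenase, air, glucose, phosphate buffer pH 7.4, 30 °C, 1 fed as vapour; EtOAc extraction (base-washed glassware)
Reagents that add atoms: dioxygen, O=O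
Why: Enzymatic arene cis-dihydroxylation (Rieske non-haem iron dioxygenase): the enzyme places both atoms of O2 on one face of the ring bond that lies ortho,meta to a methyl group, as with toluene, so the active site alone sets the 1S and 2R carbinol centres, and the host lacks the diol dehydrogenase that would rearomatise 2 to the catechol.

Step 2
Reactants: 2 (1S,2R)-3,5-dimethylcyclohexa-3,5-diene-1,2-diol
Product: 3 (3aR,7aS)-2,2,4,6-tetramethyl-3a,7a-dihydro-1,3-benzodioxole (acetonide of 2)
Conditions: Me2C(OMe)2, PPTS (cat.), CH2Cl2, 0 °C; Et3N quench; used at once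
Reagents that add atoms: 2,2-dimethoxypropane, COC(C)(C)OC
Why: Acid-catalysed transketalisation of a cis-1,2-diol, run with a weak acid in the cold because loss of the C1 hydroxyl of 2 would give a cation stabilised by both methyl groups and lead to 2,4-dimethylphenol; no stereocentre is touched and 3 is carried on at once to forestall Diels–Alder dimerisation.

Step 3
Reactants: 3 (3aR,7aS)-2,2,4,6-tetramethyl-3a,7a-dihydro-1,3-benzodioxole
Product: 4 (1S,4R,7S,8R)-7,8-(isopropylidenedioxy)-1,5-dimethyl-2,3-dioxabicyclo[2.2.2]oct-5-ene (peroxide bridge anti to the dioxolane)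
Conditions: O2, tetraphenylporphyrin (cat.), white LED, CH2Cl2, −78 °C
Reagents that add atoms: dioxygen, O=O
Why: Energy transfer from triplet tetraphenylporphyrin turns ground-state O2 into singlet oxygen, which adds in a concerted, suprafacial [4π+2π] cycloaddition to the termini of the ring-locked s-cis diene of 3, namely the methyl-bearing carbon (future C6) and the CH carbon next to the acetal (future C3). The closest known reaction type is the singlet-oxygen Diels–Alder reaction of acetonides of microbial arene cis-dihydrodiols and of α-terpinene (to ascaridole). The one ring that closes, the six-membered 1,2-dioxine O1–O2–C3–C4=C5–C6, closes by cycloaddition with both C–O bonds formed in the same event, and it appears as the peroxide bridge of a 2,3-dioxabicyclo[2.2.2]oct-5-ene. The two new stereocentres C3 and C6 are controlled by the cis-fused dioxolane, whose inward methyl group covers one diene face so that O2 enters from the other, and suprafacial addition ties C3 and C6 to each other. The step needs π-facial selectivity, secured by that acetal, and [4+2] over ene (Schenck) chemoselectivity, secured by the planar s-cis geometry, the two donor methyl groups, the aprotic solvent and the low temperature. Regiochemistry is no issue because the dienophile is symmetrical.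

Step 4
Reactants: 4 (1S,4R,7S,8R)-7,8-(isopropylidenedioxy)-1,5-dimethyl-2,3-dioxabicyclo[2.2.2]oct-5-ene
Product: 5 (1S,4R,7S,8R)-1,5-dimethyl-2,3-dioxabicyclo[2.2.2]oct-5-ene-7,8-diol
Conditions: Dowex 50WX8 (H+ form), MeOH/H2O, rt; filtration
Reagents that add atoms: none
Why: Acid-catalysed acetal hydrolysis on a sulfonic acid resin that is simply filtered off; a dialkyl peroxide is a far weaker base than the acetal oxygens, so the dioxolane should be protonated and opened first, and none of the four stereocentres takes part.

Step 5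
Reactants: 5 (1S,4R,7S,8R)-1,5-dimethyl-2,3-dioxabicyclo[2.2.2]oct-5-ene-7,8-diol
Product: 6 (3R,6S)-4,6-dimethyl-3,6-dihydro-1,2-dioxine-3,6-dicarbaldehyde (formyl groups cis)
Conditions: NaIO4 on silica gel, CH2Cl2, 0 °C; filtered, dried (MgSO4), exchanged into THF cold and used as a solution
Reagents that add atoms: none
Why: Malaprade glycol cleavage: the eclipsed cis-diol of the rigid bicycle forms the cyclic periodate ester easily, the O–O bond and the alkene are inert to periodate, and C7–C8 scission opens the carbocycle to two formyl groups that stay cis on C3 and C6 while the two carbinol stereocentres disappear.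

Step 6
Reactants: 6 (3R,6S)-4,6-dimethyl-3,6-dihydro-1,2-dioxine-3,6-dicarbaldehyde; 7 (methoxymethyl)triphenylphosphonium chloride
Product: 9 (3S,6S)-3-(2-methoxyethenyl)-4,6-dimethyl-3,6-dihydro-1,2-dioxine-6-carbaldehyde (E/Z mixture at the enol ether), via (methoxymethylidene)triphenylphosphorane 8 (not isolated)
Conditions: 7, KN(SiMe3)2, THF, 0 °C; ylide solution (1.0 equiv) added slowly to 6, THF, −78 °C; pH 7 buffer quench at −78 °C
Reagents that add atoms: (methoxymethyl)triphenylphosphonium chloride 7, COC[P+](c1ccccc1)(c1ccccc1)c1ccccc1.[Cl-]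
Why: Wittig methoxymethylenation: the ylide should add much faster to the formyl group on the tertiary carbon C3 than to the neopentyl-type one on quaternary C6, and slow inverse addition at −78 °C keeps base from ever being in excess, which limits double olefination, epimerisation at C3 and Kornblum–DeLaMare opening of the peroxide; no new stereocentre forms and the enol ether geometry does not matter.

Step 7
Reactants: 10 9-phenylnonan-1-ol
Product: 11 (9-bromononyl)benzene
Conditions: CBr4, PPh3, CH2Cl2, 0 °C
Reagents that add atoms: carbon tetrabromide, BrC(Br)(Br)Br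
Why: Appel reaction, an SN2 displacement of the alkoxyphosphonium ion of a primary alcohol by bromide under neutral conditions.

Step 8
Reactants: 11 (9-bromononyl)benzene
Product: 12 (9-phenylnonyl)triphenylphosphonium bromide
Conditions: PPh3, MeCN, reflux; recrystallised and dried
Reagents that add atoms: triphenylphosphine, c1ccc(cc1)P(c1ccccc1)c1ccccc1
Why: SN2 quaternisation of triphenylphosphine by an unhindered primary bromide; the salt is recrystallised free of PPh3, which would otherwise reduce the O–O bond in the next step.

Step 9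
Reactants: 9 (3S,6S)-3-(2-methoxyethenyl)-4,6-dimethyl-3,6-dihydro-1,2-dioxine-6-carbaldehyde; 12 (9-phenylnonyl)triphenylphosphonium bromide
Product: 14 (3S,6R)-3-(2-methoxyethenyl)-4,6-dimethyl-6-[(1Z)-10-phenyldec-1-en-1-yl]-3,6-dihydro-1,2-dioxine, via (9-phenylnonylidene)triphenylphosphorane 13 (not isolated)
Conditions: 12, NaN(SiMe3)2, THF, 0 °C; then 9, −78 to −20 °C; pH 7 buffer quench
Reagents that add atoms: (9-phenylnonyl)triphenylphosphonium bromide 12, [Br-].c1ccccc1CCCCCCCCC[P+](c1ccccc1)(c1ccccc1)c1ccccc1
Why: Wittig olefination with a non-stabilised ylide under lithium-free conditions, Z-selective through the kinetically favoured cis-oxaphosphetane; the aldehyde has no α-hydrogen, carbonyl addition at low temperature should outrun deprotonation at C3–H, and the alkene geometry is of no consequence since it is saturated in step 13.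

Step 10
Reactants: 14 (3S,6R)-3-(2-methoxyethenyl)-4,6-dimethyl-6-[(1Z)-10-phenyldec-1-en-1-yl]-3,6-dihydro-1,2-dioxine
Product: 15 2-{(3S,6R)-4,6-dimethyl-6-[(1Z)-10-phenyldec-1-en-1-yl]-3,6-dihydro-1,2-dioxin-3-yl}acetaldehyde
Conditions: 10% aq. oxalic acid on silica gel, CH2Cl2, 0 °C to rt; filtered, used crude
Reagents that add atoms: water, O
Why: Acid-catalysed enol ether hydrolysis (rate-limiting protonation of the electron-rich β-carbon, then hemiacetal collapse), for which a weak acid on wet silica suffices, so the tertiary bis-allylic C6–O bond should not ionise; C3 and C6 are untouched and 15 is used crude because a β-peroxy aldehyde can lose the peroxide by E1cB elimination.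

Step 11
Reactants: 15 2-{(3S,6R)-4,6-dimethyl-6-[(1Z)-10-phenyldec-1-en-1-yl]-3,6-dihydro-1,2-dioxin-3-yl}acetaldehyde
Product: 16 2-{(3S,6R)-4,6-dimethyl-6-[(1Z)-10-phenyldec-1-en-1-yl]-3,6-dihydro-1,2-dioxin-3-yl}acetic acid
Conditions: NaClO2, NaH2PO4, 2-methyl-2-butene (large excess), t-BuOH/H2O, 0 °C
Reagents that add atoms: sodium chlorite, [Na+].[O-]Cl=O
Why: Pinnick (Lindgren) oxidation: chlorous acid adds to the aldehyde and fragments to the acid and HOCl at about pH 4, too mild for β-elimination, and the excess 2-methyl-2-butene takes up HOCl before it reaches the two alkenes of the substrate.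

Step 12
Reactants: 16 2-{(3S,6R)-4,6-dimethyl-6-[(1Z)-10-phenyldec-1-en-1-yl]-3,6-dihydro-1,2-dioxin-3-yl}acetic acid
Product: 17 (3R,4S,4aR,7aS)-4-iodo-3,4a-dimethyl-3-[(1Z)-10-phenyldec-1-en-1-yl]-4,4a,7,7a-tetrahydro-3H-furo[3,2-c][1,2]dioxin-6-one (cis-fused iodolactone; 3S,4R,5S,6R in the atom labels above)
Conditions: I2, NaHCO3, MeCN, 0 °C, dark
Reagents that add atoms: iodine, II
Why: Iodolactonisation (5-exo, Markovnikov, anti addition): reversible iodonium formation on C4=C5 is productive only on the face opposite the C3 acetic acid arm, whose carboxylate opens it at the tertiary carbon C4, so C4 is set cis to C3 by the two-atom tether and iodine ends up trans on C5; the chain alkene has no nucleophile within reach of a small ring and stays unchanged.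

Step 13
Reactants: 17 cis-fused iodolactone with the (1Z)-10-phenyldec-1-en-1-yl chain
Product: 18 (3R,4S,4aR,7aS)-4-iodo-3,4a-dimethyl-3-(10-phenyldecyl)-4,4a,7,7a-tetrahydro-3H-furo[3,2-c][1,2]dioxin-6-one
Conditions: KO2CN=NCO2K (excess, in portions), AcOH, MeOH/CH2Cl2, 0 °C to rt
Reagents that add atoms: none
Why: Diimide reduction, a concerted syn transfer of two hydrogens that leaves O–O, C–I and lactone alone; it is placed before the radical step because a C5 radical next to an alkenyl-bearing C6 would undergo 1,2-vinyl migration through a cyclopropylcarbinyl radical and then break the peroxide.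

Step 14
Reactants: 18 (3R,4S,4aR,7aS)-4-iodo-3,4a-dimethyl-3-(10-phenyldecyl)-4,4a,7,7a-tetrahydro-3H-furo[3,2-c][1,2]dioxin-6-one
Product: 19 (3R,4aS,7aS)-3,4a-dimethyl-3-(10-phenyldecyl)-4,4a,7,7a-tetrahydro-3H-furo[3,2-c][1,2]dioxin-6-one (CNP0407146.3; 3S,4S,6R in the atom labels above)
Conditions: Bu3SnH (excess), Et3B (cat.), air, toluene, 0 °C
Reagents that add atoms: none
Why: Radical chain dehalogenation with tin hydride, started by Et3B and air at 0 °C: iodine abstraction is far faster than attack of the stannyl radical on O–O, and the ring-held C5 radical cannot align with the O1–O2 or C6–O1 bonds, so a high hydride concentration should trap it first; the C5 stereocentre is erased and C3, C4 and C6 are untouched.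

Compound list
1 | m-xylene | Cc1cccc(C)c1 | starting material
2 | (1S,2R)-3,5-dimethylcyclohexa-3,5-diene-1,2-diol | CC1=CC(C)=C[C@H](O)[C@@H]1O | intermediate
3 | (3aR,7aS)-2,2,4,6-tetramethyl-3a,7a-dihydro-1,3-benzodioxole | CC1=CC(C)=C[C@@H]2OC(C)(C)O[C@H]12 | intermediate
4 | (1S,4R,7S,8R)-7,8-(isopropylidenedioxy)-1,5-dimethyl-2,3-dioxabicyclo[2.2.2]oct-5-ene | C[C@]12OO[C@H](C(C)=C1)[C@@H]3OC(C)(C)O[C@H]23 | intermediate
5 | (1S,4R,7S,8R)-1,5-dimethyl-2,3-dioxabicyclo[2.2.2]oct-5-ene-7,8-diol | C[C@]12OO[C@H](C(C)=C1)[C@H](O)[C@@H]2O | intermediate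
6 | (3R,6S)-4,6-dimethyl-3,6-dihydro-1,2-dioxine-3,6-dicarbaldehyde | C[C@]1(C=O)OO[C@@H](C=O)C(C)=C1 | intermediate
7 | (methoxymethyl)triphenylphosphonium chloride | COC[P+](c1ccccc1)(c1ccccc1)c1ccccc1.[Cl-] | starting material
8 | (methoxymethylidene)triphenylphosphorane | COC=P(c1ccccc1)(c1ccccc1)c1ccccc1 | intermediate
9 | (3S,6S)-3-(2-methoxyethenyl)-4,6-dimethyl-3,6-dihydro-1,2-dioxine-6-carbaldehyde | C[C@]1(C=O)OO[C@@H](C=COC)C(C)=C1 | intermediate
10 | 9-phenylnonan-1-ol | OCCCCCCCCCc1ccccc1 | starting material
11 | (9-bromononyl)benzene | BrCCCCCCCCCc1ccccc1 | intermediate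
12 | (9-phenylnonyl)triphenylphosphonium bromide | [Br-].c1ccccc1CCCCCCCCC[P+](c1ccccc1)(c1ccccc1)c1ccccc1 | intermediate
13 | (9-phenylnonylidene)triphenylphosphorane | c1ccccc1CCCCCCCCC=P(c1ccccc1)(c1ccccc1)c1ccccc1 | intermediate
14 | (3S,6R)-3-(2-methoxyethenyl)-4,6-dimethyl-6-[(1Z)-10-phenyldec-1-en-1-yl]-3,6-dihydro-1,2-dioxine | C[C@]1(/C=C\CCCCCCCCc2ccccc2)OO[C@@H](C=COC)C(C)=C1 | intermediate
15 | 2-{(3S,6R)-4,6-dimethyl-6-[(1Z)-10-phenyldec-1-en-1-yl]-3,6-dihydro-1,2-dioxin-3-yl}acetaldehyde | C[C@]1(/C=C\CCCCCCCCc2ccccc2)OO[C@@H](CC=O)C(C)=C1 | intermediate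
16 | 2-{(3S,6R)-4,6-dimethyl-6-[(1Z)-10-phenyldec-1-en-1-yl]-3,6-dihydro-1,2-dioxin-3-yl}acetic acid | C[C@]1(/C=C\CCCCCCCCc2ccccc2)OO[C@@H](CC(=O)O)C(C)=C1 | intermediate
17 | (3R,4S,4aR,7aS)-4-iodo-3,4a-dimethyl-3-[(1Z)-10-phenyldec-1-en-1-yl]-4,4a,7,7a-tetrahydro-3H-furo[3,2-c][1,2]dioxin-6-one | C[C@@]1(/C=C\CCCCCCCCc2ccccc2)[C@@H](I)[C@]2(C)OC(=O)C[C@@H]2OO1 | intermediate
18 | (3R,4S,4aR,7aS)-4-iodo-3,4a-dimethyl-3-(10-phenyldecyl)-4,4a,7,7a-tetrahydro-3H-furo[3,2-c][1,2]dioxin-6-one | C[C@@]1(CCCCCCCCCCc2ccccc2)[C@@H](I)[C@]2(C)OC(=O)C[C@@H]2OO1 | intermediate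
19 | (3R,4aS,7aS)-3,4a-dimethyl-3-(10-phenyldecyl)-4,4a,7,7a-tetrahydro-3H-furo[3,2-c][1,2]dioxin-6-one | C[C@@]1(CCCCCCCCCCc2ccccc2)C[C@]2(C)OC(=O)C[C@@H]2OO1 | target

Total step count: 14. Longest linear sequence: 12 steps from 1 (steps 1 to 6 and 9 to 14); steps 7 and 8 form the side branch.

Steps most likely to fail

Step 6. The ylide may discriminate poorly between the two formyl groups, so that the wrong arm or both arms are olefinated. The basic ylide may also remove the acidic C3–H of the α-peroxy aldehyde, leading to epimerisation or Kornblum–DeLaMare opening of the O–O bond.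

- The fallback sets out from 6 and comes back at 14. It tells the arms apart at the alcohol level, under conditions that are not strongly basic.
- The cold solution of 6 is reduced (NaBH4, CeCl3·7H2O, MeOH/CH2Cl2, −78 °C) to (3R,6S)-3,6-bis(hydroxymethyl)-4,6-dimethyl-3,6-dihydro-1,2-dioxine F1.
- tert-Butyldimethylsilyl chloride and imidazole at −20 °C should silylate only the less hindered alcohol on the C3 arm, giving the C3 mono(tert-butyldimethylsilyl) ether F2.
- Dess–Martin periodinane buffered with NaHCO3 oxidises the neopentyl alcohol to the non-enolisable C6 carbaldehyde F3.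
- Ylide 13 converts it into the (Z)-alkenyl silyl ether F4, and HF·pyridine frees the C3 hydroxymethyl dioxine F5.
- A second Dess–Martin oxidation gives the C3 carbaldehyde F6.
- F6 meets ylide 8 at −78 °C only in the last operation, with no second aldehyde competing, and gives 14.

Step 4. Acid may ionise or solvolyse the tertiary allylic C–O bond of the peroxide bridge faster than the rigid dioxolane is hydrolysed.

- The fallback sets out from 2 and comes back at 5. It replaces the ketal by fluoride-labile silyl ethers, which also spares 2 the acid of step 2.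
- Triethylsilyl chloride and imidazole in DMF at 0 °C give the bis(triethylsilyl) ether of 2 F7.
- The same photooxygenation (O2, tetraphenylporphyrin, light, CH2Cl2, −78 °C), now anti to the two silyloxy groups, gives the bis(triethylsilyl) ether of 5 F8.
- HF·pyridine buffered with pyridine in THF at 0 °C then releases 5.

Step 3. The ene pathway may compete with cycloaddition, either at the two allylic methyl groups or at the allylic acetal C–H bonds that lie on the open face. Prolonged irradiation may also degrade the endoperoxide.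

- The fallback sets out from 3 and comes back at 4. It forms the same two C–O bonds without any singlet oxygen, by a cation-radical chain oxygenation.
- Catalytic (4-BrC6H4)3N SbCl6 in CH2Cl2 at −78 °C under ground-state O2 oxidises the electron-rich diene to its radical cation.
- Triplet O2 adds to one diene terminus on the open face, and the peroxyl centre closes on the other terminus of the same face.
- Electron transfer from a further molecule of 3 carries the chain.
- With no singlet oxygen present the ene channel is closed, and no compound outside the list arises (none F0).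

Further compounds
F1 | step 6 | (3R,6S)-3,6-bis(hydroxymethyl)-4,6-dimethyl-3,6-dihydro-1,2-dioxine | C[C@]1(CO)OO[C@@H](CO)C(C)=C1
F2 | step 6 | [(3R,6S)-3-(tert-butyldimethylsilyloxymethyl)-4,6-dimethyl-3,6-dihydro-1,2-dioxin-6-yl]methanol | C[C@]1(CO)OO[C@@H](CO[Si](C)(C)C(C)(C)C)C(C)=C1
F3 | step 6 | (3R,6S)-3-(tert-butyldimethylsilyloxymethyl)-4,6-dimethyl-3,6-dihydro-1,2-dioxine-6-carbaldehyde | C[C@]1(C=O)OO[C@@H](CO[Si](C)(C)C(C)(C)C)C(C)=C1
F4 | step 6 | (3R,6R)-3-(tert-butyldimethylsilyloxymethyl)-4,6-dimethyl-6-[(1Z)-10-phenyldec-1-en-1-yl]-3,6-dihydro-1,2-dioxine | C[C@]1(/C=C\CCCCCCCCc2ccccc2)OO[C@@H](CO[Si](C)(C)C(C)(C)C)C(C)=C1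
F5 | step 6 | {(3R,6R)-4,6-dimethyl-6-[(1Z)-10-phenyldec-1-en-1-yl]-3,6-dihydro-1,2-dioxin-3-yl}methanol | C[C@]1(/C=C\CCCCCCCCc2ccccc2)OO[C@@H](CO)C(C)=C1
F6 | step 6 | (3R,6R)-4,6-dimethyl-6-[(1Z)-10-phenyldec-1-en-1-yl]-3,6-dihydro-1,2-dioxine-3-carbaldehyde | C[C@]1(/C=C\CCCCCCCCc2ccccc2)OO[C@@H](C=O)C(C)=C1
F7 | step 4 | bis(triethylsilyl) ether of 2 | CC1=CC(C)=C[C@H](O[Si](CC)(CC)CC)[C@@H]1O[Si](CC)(CC)CC
F8 | step 4 | bis(triethylsilyl) ether of 5 | C[C@]12OO[C@H](C(C)=C1)[C@H](O[Si](CC)(CC)CC)[C@@H]2O[Si](CC)(CC)CC
F0 | step 3 | none | none
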